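**Plan**
- Feature: the target is an oxolane (O1; C2 4-hydroxyphenyl; C3 2,4-dihydroxybenzoyl; C4 4-hydroxybenzyl; C5 2,4-dihydroxyphenyl) whose C3 carries an exocyclic carbonyl carbon. It is formally a 2,6-diaryl-5-benzyloxan-4-one whose ring carbonyl carbon has been extruded between C3 and C4, the retron of a Wolff ring contraction of a 3-diazooxan-4-one.
- Cuts, in retrosynthetic order: the five phenol O–benzyl bonds; the carbonyl–aryl bond of the benzoyl group; ring bond C3–C4 together with the amide C–N bond (ketene from the diazo ketone); the C2–aryl bond; the O1–C2 bond; the C3–carbonyl bond; the C4–C5 bond.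
- Forward: an anti-aldol reaction joins C4 to C5 on an open chain; the chain closes to the six-membered oxacycle (6-endo-dig); the C2 aryl group is added by conjugate addition; diazo transfer and photolysis contract the oxane to the oxolane (the only ring of the target, formed in the key step); the aryl ketone and the free phenols come last.
- Stereochemistry: C4 and C5 from the (S)-oxazolidinone-controlled anti-aldol; C2 from axial conjugate addition trans to the C5 aryl group; C4 passes through the 1,2-shift with retention; C3 is set last by base equilibration to the all-trans ring.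

Key step: step 8

Assumption: the magnesium-catalysed aldol is taken to follow the facial sense known for simpler N-acyl oxazolidinones (chelated Z-enolate attacked anti to the auxiliary benzyl group, anti product); if it ran the other way, the (R)-auxiliary would be used.

Numbering used for the oxanes of steps 6–8: O1, C2 (4-(benzyloxy)phenyl), C3, C4 (carbonyl), C5 (benzyl-bearing), C6 (2,4-bis(benzyloxy)phenyl).

Step 1
Reactants: 1 3-[4-(benzyloxy)phenyl]propanoic acid; 2 (S)-4-benzyloxazolidin-2-one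
Product: 4 (S)-4-benzyl-3-{3-[4-(benzyloxy)phenyl]propanoyl}oxazolidin-2-one, via mixed pivalic anhydride 3 (not isolated)
Conditions: PivCl, Et3N, THF, −20 °C; then 2, LiCl, −20 °C → rt
Reagents that add atoms: none
Why: Standard N-acylation of an oxazolidinone auxiliary through the mixed pivalic anhydride (LiCl/Et3N protocol), the nitrogen attacking the less hindered carbonyl group of the anhydride.

Step 2
Reactants: 4 (S)-4-benzyl-3-{3-[4-(benzyloxy)phenyl]propanoyl}oxazolidin-2-one; 5 2,4-bis(benzyloxy)benzaldehyde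
Product: 7 (S)-4-benzyl-3-{(2R,3S)-3-[2,4-bis(benzyloxy)phenyl]-2-[4-(benzyloxy)benzyl]-3-hydroxypropanoyl}oxazolidin-2-one, via aldol trimethylsilyl ether 6 (not isolated)
Conditions: MgCl2 (0.2 equiv), Et3N, TMSCl, EtOAc, rt; then AcOH, THF/H2O, rt
Reagents that add atoms: none
Why: Magnesium-halide-catalysed direct anti-aldol reaction of an N-acyl oxazolidinone: Et3N enolises the MgCl2-chelated imide to the Z-enolate, the non-enolisable aldehyde adds on the face away from the auxiliary benzyl group through a boat-like transition state, and O-silylation by TMSCl makes the addition irreversible and frees the catalyst, which sets the α-carbon as R and the carbinol as S (the future C4 and C5, anti).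

Step 3
Reactants: 7 (S)-4-benzyl-3-{(2R,3S)-3-[2,4-bis(benzyloxy)phenyl]-2-[4-(benzyloxy)benzyl]-3-hydroxypropanoyl}oxazolidin-2-one
Product: 8 (2R,3S)-3-[2,4-bis(benzyloxy)phenyl]-2-[4-(benzyloxy)benzyl]-3-hydroxy-N-methoxy-N-methylpropanamide
Conditions: MeNH(OMe)·HCl, AlMe3, CH2Cl2, −10 → 0 °C; aq. potassium sodium tartrate
Reagents that add atoms: N,O-dimethylhydroxylamine hydrochloride, CNOC.Cl
Why: Aluminium-amide transamidation to the Weinreb amide, steered to the exocyclic imide carbonyl by the aluminium alkoxide of the free β-hydroxyl group, with no stereocentre involved.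

Step 4
Reactants: 8 (2R,3S)-3-[2,4-bis(benzyloxy)phenyl]-2-[4-(benzyloxy)benzyl]-3-hydroxy-N-methoxy-N-methylpropanamide
Product: 9 (4R,5S)-5-[2,4-bis(benzyloxy)phenyl]-4-[4-(benzyloxy)benzyl]-5-hydroxypent-1-yn-3-one
Conditions: HC≡CMgBr (4 equiv), THF, 0 °C → rt; aq. NH4Cl
Reagents that add atoms: ethynylmagnesium bromide, C#C[Mg]Br
Why: Weinreb ketone synthesis: the magnesium-chelated tetrahedral adduct persists until the quench, so the alkynyl ketone should form without over-addition or retro-aldol cleavage, one equivalent of the Grignard reagent merely deprotonating the hydroxyl group.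

Step 5
Reactants: 9 (4R,5S)-5-[2,4-bis(benzyloxy)phenyl]-4-[4-(benzyloxy)benzyl]-5-hydroxypent-1-yn-3-one
Product: 10 (2S,3R)-2-[2,4-bis(benzyloxy)phenyl]-3-[4-(benzyloxy)benzyl]-2,3-dihydro-4H-pyran-4-one
Conditions: Ph3PAuCl (5 mol%), AgOTf (5 mol%), CH2Cl2, rt, dark
Reagents that add atoms: none
Why: π-Acid-catalysed 6-endo-dig hydroalkoxylation of a β-hydroxy ynone (Ph3PAuOTf formed in situ), the ynone polarity making the endo mode the only productive one; the neutral conditions leave the α-stereocentre and the electron-rich benzylic carbinol untouched, so the anti-aldol relationship becomes 2,3-trans.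

Step 6
Reactants: 10 (2S,3R)-2-[2,4-bis(benzyloxy)phenyl]-3-[4-(benzyloxy)benzyl]-2,3-dihydro-4H-pyran-4-one; 11 1-(benzyloxy)-4-bromobenzene
Product: 14 (2S,5R,6S)-6-[2,4-bis(benzyloxy)phenyl]-5-[4-(benzyloxy)benzyl]-2-[4-(benzyloxy)phenyl]oxan-4-one, via arylmagnesium bromide 12 (not isolated), via trimethylsilyl enol ether 13 (not isolated)
Conditions: 11 (2.5 equiv), Mg, THF, 40 °C; then CuBr·SMe2 (0.2 equiv), TMSCl, 10, THF, −78 → −40 °C; then 1 M HCl, THF, 0 °C
Reagents that add atoms: none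
Why: Copper-catalysed, TMSCl-accelerated conjugate addition of an aryl Grignard reagent to the vinylogous ester: axial attack on the half-chair with the existing aryl and benzyl groups pseudo-equatorial places the new aryl group trans to the aryl group across the ring oxygen (the usual 2,6-trans outcome for 2-substituted dihydropyranones), and cold hydrolysis of the silyl enol ether gives the kinetic trans ether no chance to equilibrate by retro-oxa-Michael opening.

Step 7
Reactants: 14 (2S,5R,6S)-6-[2,4-bis(benzyloxy)phenyl]-5-[4-(benzyloxy)benzyl]-2-[4-(benzyloxy)phenyl]oxan-4-one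
Product: 16 (2R,5R,6S)-6-[2,4-bis(benzyloxy)phenyl]-5-[4-(benzyloxy)benzyl]-2-[4-(benzyloxy)phenyl]-3-diazooxan-4-one, via trifluoroacetyl ketone 15 (not isolated)
Conditions: LiN(SiMe3)2, THF, −78 °C; CF3CO2CH2CF3, −78 °C; 5% aq. HCl; then MsN3, Et3N, H2O (1 equiv), MeCN, rt
Reagents that add atoms: methanesulfonyl azide, CS(=O)(=O)N=[N+]=[N-]
Why: Deacylative (detrifluoroacetylative) Regitz diazo transfer: LiN(SiMe3)2 deprotonates the CH2 group kinetically in preference to the benzyl-substituted CH, C-trifluoroacetylation activates that carbon, and MsN3/Et3N delivers the diazo group with loss of the trifluoroacetyl group as the N-sulfonyl amide, the low temperature of the enolate stage guarding the 2,6-trans ether against E1cB opening.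

Step 8
Reactants: 16 (2R,5R,6S)-6-[2,4-bis(benzyloxy)phenyl]-5-[4-(benzyloxy)benzyl]-2-[4-(benzyloxy)phenyl]-3-diazooxan-4-one
Product: 18 (2S,4S,5S)-5-[2,4-bis(benzyloxy)phenyl]-4-[4-(benzyloxy)benzyl]-2-[4-(benzyloxy)phenyl]-N-methoxy-N-methyloxolane-3-carboxamide (C3 epimer mixture), via ketene 17 (not isolated)
Conditions: hν (medium-pressure Hg lamp, Pyrex filter, λ > 300 nm), MeNH(OMe) (5 equiv), THF, 0 °C, Ar
Reagents that add atoms: N,O-dimethylhydroxylamine, CNOC
Why: Direct excitation of the diazo ketone, which the ring holds s-cis, expels N2 while the benzyl-bearing oxane carbon C5, the only carbon substituent on the carbonyl carbon C4, shifts to the diazo carbon C3; the oxane thereby becomes an oxolane carrying the former C4 as an exocyclic ketene (17), and MeNH(OMe) adds to the ketene carbon to give the amide after tautomerisation. The closest known reaction type is this very one, the photochemical Wolff ring contraction of cyclic 2-diazo ketones with capture of the ketene by an N–H nucleophile. The five-membered ring (O1, C2, C3, C4, C5 of the target) is closed not by cyclisation but by ring contraction: its C3–C4 bond arises by a suprafacial 1,2-alkyl shift with retention at the migrating carbon, so the configuration installed there in step 2 is kept. The one new stereocentre, C3, is fixed when the amide enol is protonated; the proton should arrive on the face away from the two flanking substituents, which favours the 2,3-cis-3,4-cis epimer, so 18 is carried forward as a C3 epimer mixture and C3 is corrected under thermodynamic control in step 11. The selectivity required is alkyl shift over 1,2-hydride shift from C2–H and over capture of the carbene by the amine; the enforced s-cis geometry (loss of N2 concerted with migration under direct irradiation) and the single migrating group on the carbonyl carbon should secure it, and the Pyrex cut-off keeps the aryl benzyl ethers unexcited.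

Step 9
Reactants: 19 4-bromobenzene-1,3-diol (4-bromoresorcinol)
Product: 20 1-bromo-2,4-bis(benzyloxy)benzene
Conditions: BnBr, K2CO3, DMF, 60 °C
Reagents that add atoms: benzyl bromide, BrCc1ccccc1
Why: Williamson ether synthesis on both phenols.

Step 10
Reactants: 18 (2S,4S,5S)-5-[2,4-bis(benzyloxy)phenyl]-4-[4-(benzyloxy)benzyl]-2-[4-(benzyloxy)phenyl]-N-methoxy-N-methyloxolane-3-carboxamide (C3 epimer mixture); 20 1-bromo-2,4-bis(benzyloxy)benzene
Product: 22 [2,4-bis(benzyloxy)phenyl]{(2S,4S,5S)-5-[2,4-bis(benzyloxy)phenyl]-4-[4-(benzyloxy)benzyl]-2-[4-(benzyloxy)phenyl]oxolan-3-yl}methanone (C3 epimer mixture), via aryllithium 21 (not isolated)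
Conditions: 20, n-BuLi, THF, −78 °C; then 18, −78 → −20 °C; aq. NH4Cl
Reagents that add atoms: none
Why: Bromine–lithium exchange followed by Weinreb ketone synthesis: the five-membered lithium chelate holds the tetrahedral adduct until the quench so that only the ketone should form, and the C3 epimer composition is simply carried through.

Step 11
Reactants: 22 [2,4-bis(benzyloxy)phenyl]{(2S,4S,5S)-5-[2,4-bis(benzyloxy)phenyl]-4-[4-(benzyloxy)benzyl]-2-[4-(benzyloxy)phenyl]oxolan-3-yl}methanone (C3 epimer mixture)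
Product: 23 [2,4-bis(benzyloxy)phenyl]{(2S,3S,4S,5S)-5-[2,4-bis(benzyloxy)phenyl]-4-[4-(benzyloxy)benzyl]-2-[4-(benzyloxy)phenyl]oxolan-3-yl}methanone
Conditions: K2CO3 (0.5 equiv), MeOH/THF 1:2, rt
Reagents that add atoms: none
Why: Base-mediated thermodynamic epimerisation α to the aryl ketone (through the enolate, or through reversible retro-oxa-Michael opening and 5-exo-trig reclosure): the isomer with every pair of neighbouring ring substituents trans is the most stable, so C3 (and C2, should the ring open) should converge on the required configuration, while C4 and C5 are not epimerisable under these mild conditions.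

Step 12
Reactants: 23 [2,4-bis(benzyloxy)phenyl]{(2S,3S,4S,5S)-5-[2,4-bis(benzyloxy)phenyl]-4-[4-(benzyloxy)benzyl]-2-[4-(benzyloxy)phenyl]oxolan-3-yl}methanone
Product: 24 (2,4-dihydroxyphenyl)[(2S,3S,4S,5S)-5-(2,4-dihydroxyphenyl)-4-(4-hydroxybenzyl)-2-(4-hydroxyphenyl)oxolan-3-yl]methanone
Conditions: H2 (1 atm), Pd/C (10 wt%), EtOAc/MeOH 1:1, rt
Reagents that add atoms: none
Why: Catalytic hydrogenolysis of the five aryl benzyl ethers under neutral conditions; phenolic O–CH2Ph bonds are cleaved far faster than the hindered ring C–O bonds (as in debenzylations of flavans and 2,5-diaryloxolane lignans) or the electron-rich aryl ketone, so the four stereocentres should be untouched.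

**Compound list**
1 | 3-[4-(benzyloxy)phenyl]propanoic acid | OC(=O)CCc1ccc(OCc2ccccc2)cc1 | starting material
2 | (S)-4-benzyloxazolidin-2-one | O=C1N[C@@H](Cc2ccccc2)CO1 | starting material
3 | 3-[4-(benzyloxy)phenyl]propanoic pivalic anhydride | CC(C)(C)C(=O)OC(=O)CCc1ccc(OCc2ccccc2)cc1 | intermediate
4 | (S)-4-benzyl-3-{3-[4-(benzyloxy)phenyl]propanoyl}oxazolidin-2-one | O=C1OC[C@H](Cc2ccccc2)N1C(=O)CCc1ccc(OCc2ccccc2)cc1 | intermediate
5 | 2,4-bis(benzyloxy)benzaldehyde | O=Cc1ccc(OCc2ccccc2)cc1OCc1ccccc1 | starting material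
6 | (S)-4-benzyl-3-{(2R,3S)-3-[2,4-bis(benzyloxy)phenyl]-2-[4-(benzyloxy)benzyl]-3-(trimethylsilyloxy)propanoyl}oxazolidin-2-one | O=C1OC[C@H](Cc2ccccc2)N1C(=O)[C@H](Cc1ccc(OCc2ccccc2)cc1)[C@H](O[Si](C)(C)C)c1ccc(OCc2ccccc2)cc1OCc1ccccc1 | intermediate
7 | (S)-4-benzyl-3-{(2R,3S)-3-[2,4-bis(benzyloxy)phenyl]-2-[4-(benzyloxy)benzyl]-3-hydroxypropanoyl}oxazolidin-2-one | O=C1OC[C@H](Cc2ccccc2)N1C(=O)[C@H](Cc1ccc(OCc2ccccc2)cc1)[C@H](O)c1ccc(OCc2ccccc2)cc1OCc1ccccc1 | intermediate
8 | (2R,3S)-3-[2,4-bis(benzyloxy)phenyl]-2-[4-(benzyloxy)benzyl]-3-hydroxy-N-methoxy-N-methylpropanamide | CON(C)C(=O)[C@H](Cc1ccc(OCc2ccccc2)cc1)[C@H](O)c1ccc(OCc2ccccc2)cc1OCc1ccccc1 | intermediate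
9 | (4R,5S)-5-[2,4-bis(benzyloxy)phenyl]-4-[4-(benzyloxy)benzyl]-5-hydroxypent-1-yn-3-one | C#CC(=O)[C@H](Cc1ccc(OCc2ccccc2)cc1)[C@H](O)c1ccc(OCc2ccccc2)cc1OCc1ccccc1 | intermediate
10 | (2S,3R)-2-[2,4-bis(benzyloxy)phenyl]-3-[4-(benzyloxy)benzyl]-2,3-dihydro-4H-pyran-4-one (2,3-trans) | O=C1C=CO[C@H](c2ccc(OCc3ccccc3)cc2OCc2ccccc2)[C@H]1Cc1ccc(OCc2ccccc2)cc1 | intermediate
11 | 1-(benzyloxy)-4-bromobenzene | Brc1ccc(OCc2ccccc2)cc1 | starting material
12 | [4-(benzyloxy)phenyl]magnesium bromide | Br[Mg]c1ccc(OCc2ccccc2)cc1 | intermediate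
13 | (2S,5R,6S)-6-[2,4-bis(benzyloxy)phenyl]-5-[4-(benzyloxy)benzyl]-2-[4-(benzyloxy)phenyl]-4-(trimethylsilyloxy)-5,6-dihydro-2H-pyran | C[Si](C)(C)OC1=C[C@@H](c2ccc(OCc3ccccc3)cc2)O[C@H](c2ccc(OCc3ccccc3)cc2OCc2ccccc2)[C@H]1Cc1ccc(OCc2ccccc2)cc1 | intermediate
14 | (2S,5R,6S)-6-[2,4-bis(benzyloxy)phenyl]-5-[4-(benzyloxy)benzyl]-2-[4-(benzyloxy)phenyl]oxan-4-one (2,6-trans; 5,6-trans) | O=C1C[C@@H](c2ccc(OCc3ccccc3)cc2)O[C@H](c2ccc(OCc3ccccc3)cc2OCc2ccccc2)[C@H]1Cc1ccc(OCc2ccccc2)cc1 | intermediate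
15 | (2S,5R,6S)-6-[2,4-bis(benzyloxy)phenyl]-5-[4-(benzyloxy)benzyl]-2-[4-(benzyloxy)phenyl]-3-(trifluoroacetyl)oxan-4-one (C3 unassigned; drawn as the diketone) | O=C1C(C(=O)C(F)(F)F)[C@@H](c2ccc(OCc3ccccc3)cc2)O[C@H](c2ccc(OCc3ccccc3)cc2OCc2ccccc2)[C@H]1Cc1ccc(OCc2ccccc2)cc1 | intermediate
16 | (2R,5R,6S)-6-[2,4-bis(benzyloxy)phenyl]-5-[4-(benzyloxy)benzyl]-2-[4-(benzyloxy)phenyl]-3-diazooxan-4-one (same spatial arrangement as 14; the C2 descriptor changes only because the diazo carbon outranks aryl) | O=C1C(=[N+]=[N-])[C@@H](c2ccc(OCc3ccccc3)cc2)O[C@H](c2ccc(OCc3ccccc3)cc2OCc2ccccc2)[C@H]1Cc1ccc(OCc2ccccc2)cc1 | intermediate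
17 | {5-[2,4-bis(benzyloxy)phenyl]-4-[4-(benzyloxy)benzyl]-2-[4-(benzyloxy)phenyl]oxolan-3-ylidene}methanone (ketene; C2, C4 and C5 arranged as in 18) | O=C=C1[C@H](Cc2ccc(OCc3ccccc3)cc2)[C@@H](c2ccc(OCc3ccccc3)cc2OCc2ccccc2)O[C@@H]1c1ccc(OCc2ccccc2)cc1 | intermediate
18 | (2S,4S,5S)-5-[2,4-bis(benzyloxy)phenyl]-4-[4-(benzyloxy)benzyl]-2-[4-(benzyloxy)phenyl]-N-methoxy-N-methyloxolane-3-carboxamide (C3 epimer mixture; 2,5-trans and 4,5-trans) | CON(C)C(=O)C1[C@H](Cc2ccc(OCc3ccccc3)cc2)[C@@H](c2ccc(OCc3ccccc3)cc2OCc2ccccc2)O[C@@H]1c1ccc(OCc2ccccc2)cc1 | intermediate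
19 | 4-bromobenzene-1,3-diol (4-bromoresorcinol) | Oc1ccc(Br)c(O)c1 | starting material
20 | 1-bromo-2,4-bis(benzyloxy)benzene | Brc1ccc(OCc2ccccc2)cc1OCc1ccccc1 | intermediate
21 | [2,4-bis(benzyloxy)phenyl]lithium | [Li]c1ccc(OCc2ccccc2)cc1OCc1ccccc1 | intermediate
22 | [2,4-bis(benzyloxy)phenyl]{(2S,4S,5S)-5-[2,4-bis(benzyloxy)phenyl]-4-[4-(benzyloxy)benzyl]-2-[4-(benzyloxy)phenyl]oxolan-3-yl}methanone (C3 epimer mixture) | O=C(c1ccc(OCc2ccccc2)cc1OCc1ccccc1)C1[C@H](Cc2ccc(OCc3ccccc3)cc2)[C@@H](c2ccc(OCc3ccccc3)cc2OCc2ccccc2)O[C@@H]1c1ccc(OCc2ccccc2)cc1 | intermediate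
23 | [2,4-bis(benzyloxy)phenyl]{(2S,3S,4S,5S)-5-[2,4-bis(benzyloxy)phenyl]-4-[4-(benzyloxy)benzyl]-2-[4-(benzyloxy)phenyl]oxolan-3-yl}methanone (all-trans) | O=C(c1ccc(OCc2ccccc2)cc1OCc1ccccc1)[C@H]1[C@H](Cc2ccc(OCc3ccccc3)cc2)[C@@H](c2ccc(OCc3ccccc3)cc2OCc2ccccc2)O[C@@H]1c1ccc(OCc2ccccc2)cc1 | intermediate
24 | (2,4-dihydroxyphenyl)[(2S,3S,4S,5S)-5-(2,4-dihydroxyphenyl)-4-(4-hydroxybenzyl)-2-(4-hydroxyphenyl)oxolan-3-yl]methanone | O=C(c1ccc(O)cc1O)[C@H]1[C@H](Cc2ccc(O)cc2)[C@@H](c2ccc(O)cc2O)O[C@@H]1c1ccc(O)cc1 | target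

**Step count**
Total: 12 steps. Longest linear sequence: 11 steps (steps 1–8 and 10–12, from acid 1); step 9 is the only side branch.

**Steps most likely to fail**

Step 8 (ring contraction). Hydride shift from the benzylic, oxygen-bearing C2–H to the carbene centre, or capture of the carbene by the N–H of the trap, may outrun the 1,2-alkyl shift. The fallback is a carbene-free contraction that sets out from 10 and returns at 18. The conjugate addition of step 6 is worked up without acid so that trimethylsilyl enol ether 13 is isolated. Enol ether 13 is treated with 4-nitrobenzenesulfonyl azide (MeCN, rt → 40 °C); cycloaddition, loss of N2 and 1,2-shift of the same benzyl-bearing carbon (the sulfonyl azide ring contraction of cyclic enol ethers) should give, after aqueous work-up, the ring-contracted N-(4-nitrophenylsulfonyl)oxolane-3-carboxamide F1. N-Methylation (MeI, K2CO3, DMF) gives the activated N-methyl-N-sulfonyl amide F2 (safety-catch activation), and aminolysis with MeNH(OMe) (THF, 40 °C) returns amide 18.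

Step 10 (aryl ketone). Addition to the amide carbonyl flanked by two ring substituents may be so slow that α-deprotonation with E1cB opening of the ring, or base-induced loss of formaldehyde from the N–OMe group, takes over. The fallback sets out from 18 and returns at 22. Reduction of 18 with LiAlH4 (THF, −78 °C) stops at the chelated hemiaminal and gives on work-up the oxolane-3-carbaldehyde F3. Aryllithium 21 adds to this smaller and more electrophilic carbonyl group to give the secondary alcohol F4 (the carbinol configuration is immaterial), and oxidation with Dess–Martin periodinane (CH2Cl2, NaHCO3) gives ketone 22.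

Step 2 (anti-aldol). Addition to the electron-rich, ortho-substituted aldehyde may stall, so that enolate silylation and retro-aldol equilibration erode conversion and anti-selectivity. The fallback builds the pyranone by cycloaddition and alkylation; it sets out from 5 and returns at 10. A Ti(OiPr)4/BINOL-catalysed Mukaiyama-aldol-type hetero-Diels–Alder reaction of 5 with 1-methoxy-3-(trimethylsilyloxy)buta-1,3-diene (the BINOL antipode that gives the S carbinol) gives the silylated aldol adduct F5. TFA (CH2Cl2, 0 °C) cyclises it in the same flask to the (S)-2-aryl-2,3-dihydro-4H-pyran-4-one F6. Kinetic deprotonation at C3 with LiN(i-Pr)2 (THF, −78 °C) and alkylation with 4-(benzyloxy)benzyl bromide anti to the C2 aryl group should give 10 directly.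

**Further compounds**
F1 | step 8 | (2S,4S,5S)-5-[2,4-bis(benzyloxy)phenyl]-4-[4-(benzyloxy)benzyl]-2-[4-(benzyloxy)phenyl]-N-(4-nitrophenylsulfonyl)oxolane-3-carboxamide (C3 epimer mixture) | O=C(NS(=O)(=O)c1ccc(cc1)[N+](=O)[O-])C1[C@H](Cc2ccc(OCc3ccccc3)cc2)[C@@H](c2ccc(OCc3ccccc3)cc2OCc2ccccc2)O[C@@H]1c1ccc(OCc2ccccc2)cc1
F2 | step 8 | (2S,4S,5S)-5-[2,4-bis(benzyloxy)phenyl]-4-[4-(benzyloxy)benzyl]-2-[4-(benzyloxy)phenyl]-N-methyl-N-(4-nitrophenylsulfonyl)oxolane-3-carboxamide (C3 epimer mixture) | O=C(N(C)S(=O)(=O)c1ccc(cc1)[N+](=O)[O-])C1[C@H](Cc2ccc(OCc3ccccc3)cc2)[C@@H](c2ccc(OCc3ccccc3)cc2OCc2ccccc2)O[C@@H]1c1ccc(OCc2ccccc2)cc1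
F3 | step 10 | (2S,4S,5S)-5-[2,4-bis(benzyloxy)phenyl]-4-[4-(benzyloxy)benzyl]-2-[4-(benzyloxy)phenyl]oxolane-3-carbaldehyde (C3 epimer mixture) | O=CC1[C@H](Cc2ccc(OCc3ccccc3)cc2)[C@@H](c2ccc(OCc3ccccc3)cc2OCc2ccccc2)O[C@@H]1c1ccc(OCc2ccccc2)cc1
F4 | step 10 | [2,4-bis(benzyloxy)phenyl]{(2S,4S,5S)-5-[2,4-bis(benzyloxy)phenyl]-4-[4-(benzyloxy)benzyl]-2-[4-(benzyloxy)phenyl]oxolan-3-yl}methanol (mixture at C3 and at the carbinol) | OC(c1ccc(OCc2ccccc2)cc1OCc1ccccc1)C1[C@H](Cc2ccc(OCc3ccccc3)cc2)[C@@H](c2ccc(OCc3ccccc3)cc2OCc2ccccc2)O[C@@H]1c1ccc(OCc2ccccc2)cc1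
F5 | step 2 | (S,E)-5-[2,4-bis(benzyloxy)phenyl]-1-methoxy-5-(trimethylsilyloxy)pent-1-en-3-one | CO/C=C/C(=O)C[C@H](O[Si](C)(C)C)c1ccc(OCc2ccccc2)cc1OCc1ccccc1
F6 | step 2 | (S)-2-[2,4-bis(benzyloxy)phenyl]-2,3-dihydro-4H-pyran-4-one | O=C1C=CO[C@H](c2ccc(OCc3ccccc3)cc2OCc2ccccc2)C1
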